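**Retrosynthetic overview**
1. Target ← Ac2O acetylation of C13-OH and TBDPS removal ← transannular methyl ketalization of a C1 dimethyl ketal with the C4 tertiary OH, which closes the 1,4-oxa bridge (THF) and fixes C1.
2. Ketal precursor ← 10-membered carbocycle made by an intramolecular vinylogous aldol of the butenolide γ-CH2 (C6) onto a C5 aldehyde, then E1cB dehydration. The ring forces the C5=C6 geometry.
3. Acyclic precursor ← NHK coupling of aldehyde 16 (C8–C1 chain) with 4-bromobutenolide 20, then oxidation, ketoreductase reduction to set C8, and tigloylation.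
4. Aldehyde 16 ← Fukuyama coupling of a thioester (C10 set by Rh-catalysed asymmetric hydrogenation) with a zinc reagent from a Sharpless-epoxidation-derived tertiary carbinol (C4).
5. Ring order: butenolide (from tetronic acid, Step 14), then the 10-membered carbocycle (Step 23), then the oxa-bridged THF (Step 25).

Assumptions, stated in one line: MeOH opens itaconic anhydride at the non-conjugated carbonyl; the C5=C6 geometry of the 10-membered ring is forced to the ring-cis (target) isomer; the bridged ketalization gives the natural C1 configuration because only one C1 epimer can span the THF.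

---

**Step 1**
Reactants: 1, itaconic anhydride
Product: 2, 4-methoxy-2-methylidene-4-oxobutanoic acid (4-methyl hydrogen itaconate)
Conditions: MeOH (1.1 equiv), THF, 65 °C
Reagents that add atoms: methanol, CO
Why: Alcoholysis of the cyclic anhydride at the more electrophilic non-conjugated carbonyl gives the monoester. No stereocentre is formed.

**Step 2**
Reactants: 2
Product: 3, (R)-4-methoxy-2-methyl-4-oxobutanoic acid
Conditions: H2 (4 bar), [Rh(cod)(Me-DuPhos)]BF4 (1 mol%) with the ligand enantiomer giving the (R)-acid, MeOH, 25 °C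
Reagents that add atoms: none
Why: Rh-catalysed asymmetric hydrogenation of the 1,1-disubstituted acrylic acid sets the C10 methyl stereocentre, with the carboxylate directing the catalyst. This is the first stereocentre.

**Step 3**
Reactants: 3
Product: 4, methyl (R)-4-(ethylsulfanyl)-3-methyl-4-oxobutanoate
Conditions: EtSH, EDC·HCl, DMAP (0.1 equiv), CH2Cl2, 0 → 23 °C
Reagents that add atoms: ethanethiol, CCS
Why: Carbodiimide thioesterification is selective for the free acid over the methyl ester, and the mild conditions do not epimerise the α-centre.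

**Step 4**
Reactants: 5, 2-(benzyloxy)acetaldehyde; 6, ethyl 2-(triphenylphosphoranylidene)propanoate
Product: 7, ethyl (E)-4-(benzyloxy)-2-methylbut-2-enoate
Conditions: CH2Cl2, 25 °C
Reagents that add atoms: none
Why: A stabilised ylide in a Wittig olefination gives the E-trisubstituted enoate needed for the asymmetric epoxidation.

**Step 5**
Reactants: 7
Product: 8, (E)-4-(benzyloxy)-2-methylbut-2-en-1-ol
Conditions: DIBAL-H (2.3 equiv), CH2Cl2, −78 °C
Reagents that add atoms: none
Why: DIBAL reduces the ester to the allylic alcohol and leaves the benzyl ether and alkene intact.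

**Step 6**
Reactants: 8
Product: 9, [(2S,3S)-3-(benzyloxymethyl)-2-methyloxiran-2-yl]methanol
Conditions: Ti(OiPr)4 (10 mol%), L-(+)-diethyl tartrate (12 mol%), TBHP (2 equiv), 3 Å MS, CH2Cl2, −20 °C
Reagents that add atoms: tert-butyl hydroperoxide, CC(C)(C)OO (supplies the epoxide O)
Why: Sharpless asymmetric epoxidation of the (E)-2-methyl allylic alcohol with the L-tartrate catalyst delivers O to one face and sets the future C4 configuration.

**Step 7**
Reactants: 9
Product: 10, (2R)-4-(benzyloxy)-2-methylbutane-1,2-diol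
Conditions: LiAlH4, THF, 0 → 23 °C
Reagents that add atoms: none
Why: C2 of the epoxide is quaternary, so hydride can only open at C3. The C4–O bond is kept, so the configuration is retained and becomes (R) through a CIP priority change.

**Step 8**
Reactants: 10
Product: 11, {[(2R)-4-(benzyloxy)-2-methyl-2-(triethylsilyloxy)butyl]oxy}triethylsilane
Conditions: TESOTf (2.4 equiv), 2,6-lutidine (3 equiv), CH2Cl2, −78 → 0 °C
Reagents that add atoms: triethylsilyl triflate, CC[Si](CC)(CC)OS(=O)(=O)C(F)(F)F
Why: TESOTf silylates both the primary and the hindered tertiary alcohol, so no free OH remains for the organozinc or ketal steps.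

**Step 9**
Reactants: 11
Product: 12, (3R)-3-methyl-3,4-bis(triethylsilyloxy)butan-1-ol
Conditions: H2 (1 atm), 10% Pd/C, EtOAc, 23 °C
Reagents that add atoms: none
Why: Hydrogenolysis of the benzyl ether leaves the silyl ethers untouched.

**Step 10**
Reactants: 12
Product: 13, (R)-1-iodo-3-methyl-3,4-bis(triethylsilyloxy)butane
Conditions: I2, PPh3, imidazole, CH2Cl2, 0 °C
Reagents that add atoms: iodine, II
Why: Appel-type (Garegg–Samuelsson) iodination of the primary alcohol, buffered by imidazole, gives the primary iodide for zinc insertion.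

**Step 11**
Reactants: 13; 4
Product: 14, methyl (3R,7R)-3,7-dimethyl-4-oxo-7,8-bis(triethylsilyloxy)octanoate
Conditions: (a) 13, Zn dust, LiCl, THF, 40 °C; (b) 4, PdCl2(PPh3)2 (5 mol%), THF/toluene, 23 °C
Reagents that add atoms: none
Why: Fukuyama coupling of a thioester with an alkylzinc iodide forms the C1–C2 bond. It is chemoselective over the methyl ester and silyl ethers and does not epimerise C10.

**Step 12**
Reactants: 14
Product: 15, methyl (3R,7R)-4,4-dimethoxy-3,7-dimethyl-7,8-bis(triethylsilyloxy)octanoate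
Conditions: Me3SiOMe (2.5 equiv), TMSOTf (0.05 equiv), CH2Cl2, −78 → −40 °C
Reagents that add atoms: methoxytrimethylsilane, C[Si](C)(C)OC
Why: Noyori ketalization under non-protic, low-temperature conditions protects the C1 ketone as a dimethyl ketal. This blocks C10 enolisation and the later ketone reduction, and the TES ethers survive.

**Step 13**
Reactants: 15
Product: 16, (3R,7R)-4,4-dimethoxy-3,7-dimethyl-7,8-bis(triethylsilyloxy)octanal
Conditions: DIBAL-H (1.05 equiv), CH2Cl2, −78 °C
Reagents that add atoms: none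
Why: Partial reduction of the methyl ester to the aldehyde is stopped at −78 °C by the stable aluminium hemiacetal. The ketal and silyl ethers survive, and C10 is β to the aldehyde so it cannot epimerise.

**Step 14**
Reactants: 17, tetronic acid (furan-2,4(3H,5H)-dione)
Product: 18, 4-bromo-2-oxo-2,5-dihydrofuran-3-carbaldehyde
Conditions: POBr3 (2 equiv), DMF, 0 → 60 °C, then aqueous work-up
Reagents that add atoms: phosphoryl bromide, O=P(Br)(Br)Br; N,N-dimethylformamide, CN(C)C=O (its carbonyl carbon becomes the CHO)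
Why: Vilsmeier–Haack–Arnold bromoformylation of the cyclic β-keto-lactone formylates C3 and converts the C4 enol into a vinyl bromide.

**Step 15**
Reactants: 18
Product: 19, 4-bromo-3-(hydroxymethyl)furan-2(5H)-one
Conditions: NaBH4 (0.3 equiv), CeCl3·7H2O, MeOH/CH2Cl2, −78 °C
Reagents that add atoms: none
Why: Luche reduction is selective for the aldehyde over the lactone and the vinyl bromide.

**Step 16**
Reactants: 19
Product: 20, 4-bromo-3-{[(tert-butyldiphenylsilyl)oxy]methyl}furan-2(5H)-one
Conditions: TBDPSCl (1.1 equiv), imidazole, DMF, 0 → 23 °C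
Reagents that add atoms: tert-butyldiphenylsilyl chloride, CC(C)(C)[Si](Cl)(c1ccccc1)c1ccccc1
Why: The robust TBDPS ether keeps C13-O inert to base, acid and Cr(II) in the later steps.

**Step 17**
Reactants: 16; 20
Product: 21, 4-[(3R,7R)-1-hydroxy-4,4-dimethoxy-3,7-dimethyl-7,8-bis(triethylsilyloxy)octyl]-3-[(TBDPSoxy)methyl]furan-2(5H)-one (C1′ = C8 as a ~1:1 epimer mixture)
Conditions: CrCl2 (8 equiv), NiCl2 (0.05 equiv), DMF, 23 °C
Reagents that add atoms: none
Why: Nozaki–Hiyama–Kishi coupling of the β-bromo-enoate with the aldehyde forms the C7–C8 bond chemoselectively. The C8 carbinol is formed unselectively and its stereochemistry is reset in Steps 18–19.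

**Step 18**
Reactants: 21
Product: 22, the C8 ketone (4-acylbutenolide): 4-[(3R,7R)-4,4-dimethoxy-3,7-dimethyl-1-oxo-7,8-bis(triethylsilyloxy)octyl]-3-[(TBDPSoxy)methyl]furan-2(5H)-one
Conditions: Dess–Martin periodinane, NaHCO3, CH2Cl2, 23 °C
Reagents that add atoms: none
Why: Oxidation removes the unselectively formed C8 stereocentre so that it can be set by catalyst control. The buffer protects the ketal and TES ethers.

**Step 19**
Reactants: 22
Product: 23, the (1S)-alcohol at C8 (same skeleton as 21, with the C8 carbinol S)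
Conditions: (S)-selective ketoreductase (NADPH-dependent alcohol dehydrogenase, EC 1.1.1.-) from a KRED screen, NADP+, glucose, glucose dehydrogenase, KPi pH 7.0/DMSO (4:1), 30 °C
Reagents that add atoms: none
Why: The ketoreductase delivers hydride to one diastereotopic face of the ketone, giving the C8 (S) alcohol with enzyme control largely independent of the C10 centre. Glucose/GDH recycles the cofactor.

**Step 20**
Reactants: 23; 24, tiglic acid ((E)-2-methylbut-2-enoic acid)
Product: 25, the C8 tiglate ester of 23 ((E)-2-methylbut-2-enoate)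
Conditions: 24, 2,4,6-trichlorobenzoyl chloride, Et3N, THF, then 23, DMAP, toluene, 23 °C
Reagents that add atoms: none (the tigloyl group comes from 24)
Why: Yamaguchi esterification through the mixed anhydride acylates the hindered secondary alcohol without touching C8 or the E-alkene.

**Step 21**
Reactants: 25
Product: 26, the primary alcohol at C5 (C5-OTES removed; C4-OTES retained)
Conditions: PPTS (0.1 equiv), MeOH/CH2Cl2 (1:1), 0 °C, 1 h
Reagents that add atoms: none
Why: Mild acid cleaves the primary TES ether selectively. The tertiary TES, dimethyl ketal, tiglate and TBDPS ether survive.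

**Step 22**
Reactants: 26
Product: 27, the C5 aldehyde
Conditions: Dess–Martin periodinane, NaHCO3, CH2Cl2, 23 °C
Reagents that add atoms: none
Why: Oxidation gives an aldehyde on the quaternary C4, which is non-enolisable and cannot epimerise.

**Step 23**
Reactants: 27
Product: 28, macrocyclic aldol adduct (C5 carbinol/C6 epimers unspecified)
Conditions: LiHMDS (1.1 equiv), THF, −78 °C, substrate added by syringe pump to ~2 mM
Reagents that add atoms: none
Why: Deprotonation at the most acidic ring γ-CH2 (C6) gives the lithium dienolate, which adds to the aldehyde in an intramolecular vinylogous aldol, closing the 10-membered ring. The new C5/C6 stereocentres are destroyed in the next step.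

**Step 24**
Reactants: 28
Product: 29, macrocycle with the C5=C6 alkene: tiglate, dimethyl ketal, OTES and OTBDPS intact
Conditions: MsCl, Et3N, CH2Cl2, 0 °C; then DBU, 23 °C (one pot)
Reagents that add atoms: none
Why: Mesylation followed by E1cB elimination (acidic C6–H) gives the exocyclic alkene. Only the ring-cis geometry (C4 trans to lactone O) is accessible in the 10-membered ring, which matches the target.

**Step 25**
Reactants: 29
Product: 30, bicyclic methyl ketal with C13-OTBDPS
Conditions: CSA (0.1 equiv), MeOH (5 equiv), CH2Cl2, 23 °C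
Reagents that add atoms: none (the retained OMe comes from 29)
Why: Acid removes the tertiary TES and ionises one ketal OMe. The C4-OH adds transannularly, closing the 2-methoxy-THF. The bridged geometry allows only one C1 configuration, (1S) for C4 (R), and this is set under thermodynamic control.

**Step 26**
Reactants: 30
Product: 31, the C13 primary alcohol
Conditions: HF·pyridine, pyridine/THF, 0 → 23 °C
Reagents that add atoms: none
Why: Buffered HF removes the primary TBDPS ether and leaves the bridged ketal, tiglate and lactone untouched.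

**Step 27**
Reactants: 31
Product: 32, Vernolide-B (target)
Conditions: Ac2O, pyridine, DMAP (cat.), CH2Cl2, 0 °C
Reagents that add atoms: acetic anhydride, CC(=O)OC(C)=O
Why: Chemoselective acetylation of the only free OH gives the C13 acetate.

---

**Compound list**

| No. | Name | SMILES | Role |
|---|---|---|---|
| 1 | itaconic anhydride | C=C1CC(=O)OC1=O | starting material |
| 2 | 4-methoxy-2-methylidene-4-oxobutanoic acid | C=C(CC(=O)OC)C(=O)O | intermediate |
| 3 | (R)-4-methoxy-2-methyl-4-oxobutanoic acid | C[C@H](CC(=O)OC)C(=O)O | intermediate |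
| 4 | methyl (R)-4-(ethylsulfanyl)-3-methyl-4-oxobutanoate | C[C@H](CC(=O)OC)C(=O)SCC | intermediate |
| 5 | 2-(benzyloxy)acetaldehyde | O=CCOCc1ccccc1 | starting material |
| 6 | ethyl 2-(triphenylphosphoranylidene)propanoate | CCOC(=O)C(C)=P(c1ccccc1)(c1ccccc1)c1ccccc1 | starting material |
| 7 | ethyl (E)-4-(benzyloxy)-2-methylbut-2-enoate | CCOC(=O)/C(C)=C/COCc1ccccc1 | intermediate |
| 8 | (E)-4-(benzyloxy)-2-methylbut-2-en-1-ol | OC/C(C)=C/COCc1ccccc1 | intermediate |
| 9 | [(2S,3S)-3-(benzyloxymethyl)-2-methyloxiran-2-yl]methanol | OC[C@]1(C)O[C@H]1COCc1ccccc1 | intermediate |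
| 10 | (2R)-4-(benzyloxy)-2-methylbutane-1,2-diol | OC[C@](C)(O)CCOCc1ccccc1 | intermediate |
| 11 | bis-TES ether of 10 | CC[Si](CC)(CC)OC[C@@](C)(CCOCc1ccccc1)O[Si](CC)(CC)CC | intermediate |
| 12 | (3R)-3-methyl-3,4-bis(triethylsilyloxy)butan-1-ol | OCC[C@](C)(CO[Si](CC)(CC)CC)O[Si](CC)(CC)CC | intermediate |
| 13 | (R)-1-iodo-3-methyl-3,4-bis(triethylsilyloxy)butane | ICC[C@](C)(CO[Si](CC)(CC)CC)O[Si](CC)(CC)CC | intermediate |
| 14 | methyl (3R,7R)-3,7-dimethyl-4-oxo-7,8-bis(TESoxy)octanoate | COC(=O)C[C@@H](C)C(=O)CC[C@](C)(CO[Si](CC)(CC)CC)O[Si](CC)(CC)CC | intermediate |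
| 15 | methyl (3R,7R)-4,4-dimethoxy-3,7-dimethyl-7,8-bis(TESoxy)octanoate | COC(=O)C[C@@H](C)C(OC)(OC)CC[C@](C)(CO[Si](CC)(CC)CC)O[Si](CC)(CC)CC | intermediate |
| 16 | (3R,7R)-4,4-dimethoxy-3,7-dimethyl-7,8-bis(TESoxy)octanal | O=CC[C@@H](C)C(OC)(OC)CC[C@](C)(CO[Si](CC)(CC)CC)O[Si](CC)(CC)CC | intermediate |
| 17 | tetronic acid | O=C1COC(=O)C1 | starting material |
| 18 | 4-bromo-2-oxo-2,5-dihydrofuran-3-carbaldehyde | O=CC1=C(Br)COC1=O | intermediate |
| 19 | 4-bromo-3-(hydroxymethyl)furan-2(5H)-one | OCC1=C(Br)COC1=O | intermediate |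
| 20 | 4-bromo-3-[(TBDPSoxy)methyl]furan-2(5H)-one | CC(C)(C)[Si](c1ccccc1)(c1ccccc1)OCC1=C(Br)COC1=O | intermediate |
| 21 | C8-hydroxy NHK adduct (C8 epimer mixture) | OC(C1=C(CO[Si](c2ccccc2)(c2ccccc2)C(C)(C)C)C(=O)OC1)C[C@@H](C)C(OC)(OC)CC[C@](C)(CO[Si](CC)(CC)CC)O[Si](CC)(CC)CC | intermediate |
| 22 | C8 ketone (4-acylbutenolide) | O=C(C1=C(CO[Si](c2ccccc2)(c2ccccc2)C(C)(C)C)C(=O)OC1)C[C@@H](C)C(OC)(OC)CC[C@](C)(CO[Si](CC)(CC)CC)O[Si](CC)(CC)CC | intermediate |
| 23 | (8S)-alcohol | O[C@H](C1=C(CO[Si](c2ccccc2)(c2ccccc2)C(C)(C)C)C(=O)OC1)C[C@@H](C)C(OC)(OC)CC[C@](C)(CO[Si](CC)(CC)CC)O[Si](CC)(CC)CC | intermediate |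
| 24 | tiglic acid | C/C=C(\C)C(=O)O | starting material |
| 25 | C8 tiglate | C/C=C(\C)C(=O)O[C@H](C1=C(CO[Si](c2ccccc2)(c2ccccc2)C(C)(C)C)C(=O)OC1)C[C@@H](C)C(OC)(OC)CC[C@](C)(CO[Si](CC)(CC)CC)O[Si](CC)(CC)CC | intermediate |
| 26 | C5 primary alcohol | C/C=C(\C)C(=O)O[C@H](C1=C(CO[Si](c2ccccc2)(c2ccccc2)C(C)(C)C)C(=O)OC1)C[C@@H](C)C(OC)(OC)CC[C@](C)(CO)O[Si](CC)(CC)CC | intermediate |
| 27 | C5 aldehyde | C/C=C(\C)C(=O)O[C@H](C1=C(CO[Si](c2ccccc2)(c2ccccc2)C(C)(C)C)C(=O)OC1)C[C@@H](C)C(OC)(OC)CC[C@](C)(C=O)O[Si](CC)(CC)CC | intermediate |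
| 28 | macrocyclic aldol adduct (C5/C6 unspecified) | C/C=C(\C)C(=O)O[C@H]1C[C@@H](C)C(OC)(OC)CC[C@](C)(C(O)C3OC(=O)C(CO[Si](c4ccccc4)(c4ccccc4)C(C)(C)C)=C31)O[Si](CC)(CC)CC | intermediate |
| 29 | macrocyclic ylidene-butenolide, dimethyl ketal, C4-OTES | C/C=C(\C)C(=O)O[C@H]1C[C@@H](C)C(OC)(OC)CC[C@](C)(/C=C3/OC(=O)C(CO[Si](c4ccccc4)(c4ccccc4)C(C)(C)C)=C31)O[Si](CC)(CC)CC | intermediate |
| 30 | bridged methyl ketal, C13-OTBDPS | C/C=C(\C)C(=O)O[C@H]1C[C@@H](C)[C@]2(OC)CC[C@](C)(/C=C3/OC(=O)C(CO[Si](c4ccccc4)(c4ccccc4)C(C)(C)C)=C31)O2 | intermediate |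
| 31 | C13 alcohol | C/C=C(\C)C(=O)O[C@H]1C[C@@H](C)[C@]2(OC)CC[C@](C)(/C=C3/OC(=O)C(CO)=C31)O2 | intermediate |
| 32 | Vernolide-B | C/C=C(\C)C(=O)O[C@H]1C[C@@H](C)[C@]2(OC)CC[C@](C)(/C=C3/OC(=O)C(COC(C)=O)=C31)O2 | target |

---

**Totals:** 27 steps in total, with a longest linear sequence of 21 steps (5 → 7 → 8 → 9 → 10 → 11 → 12 → 13 → 14 → 15 → 16 → 21 → 22 → 23 → 25 → 26 → 27 → 28 → 29 → 30 → 31 → 32).

**Three steps most likely to fail**
1. **Step 23 (macro vinylogous aldol).** Risks are strain in the 10-membered ring, silanolate loss from the C13 dienolate, and deprotonation at C8 (γ′) that would epimerise C8. Fallback: convert the butenolide of 26 to its C6 diethyl phosphonate (NBS, then P(OEt)3), oxidise C5, and close the ring by a Masamune–Roush intramolecular Horner–Wadsworth–Emmons reaction.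
2. **Step 19 (ketoreductase on the lipophilic, highly electrophilic enedione-type ketone 22).** The enzyme may not accept the substrate or may give low selectivity. Fallback: replace the biocatalyst with Noyori–Ikariya asymmetric transfer hydrogenation (RuCl[(S,S)-TsDPEN](p-cymene), HCO2H/Et3N), or CBS reduction.
3. **Step 17 (NHK coupling of the hindered β-bromobutenolide with aldehyde 16).** Reductive dehalogenation or low conversion is likely. Fallback: convert 20 to the 4-iodobutenolide and do a low-temperature i-PrMgCl·LiCl halogen–metal exchange, then add to 16 in place of the chromium reaction.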